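**Plan**

Locants: unprimed atoms belong to the N1-linked indole, primed atoms to the C3'-linked 1H-indole.

1. Retrosynthesis: the bromines at C2', C3 and C2 go first (C2'–Br traced back to a C2' carboxylic acid). The primed five-membered ring is then cut at N1'–C7a' and C3a'–C3' into 3,4-dibromobenzyne and a β-(5-bromoindol-1-yl) dehydroamino ester. Its N1–C(β) bond is cut last, to 5-bromoindole and a doubly N-activated dehydroalanine.
2. Enabling feature: C3a' lies between C4'–Br and C3' while C7a' carries N1'. This is the polarity of a 3-bromoaryne, where nitrogen adds to the aryne carbon remote from bromine and the carbanion forms beside bromine. The C2' bromine descends from the ester that makes the acrylate an acceptor.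
3. Forward: the unprimed ring is bought as 5-bromoindole. A silyl triflate (three steps from 3,4-dibromophenol) and the enamide (three steps from serine methyl ester) are joined in the annulation, which closes the primed five-membered ring as an indoline.
4. Endgame: DDQ aromatises the indoline, hydroxide removes Boc and the methyl ester, and NBS installs the last three bromines, one of them by bromodecarboxylation.
5. Stereochemistry: the target has no stereocentre. The C2'/C3' centres of the indoline form as a racemic pair and are erased on dehydrogenation.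

Key step: step 7

Assumption: the target SMILES gives no configuration for the hindered N1–C3' axis, so the compound is made as the racemate with respect to that axis.
Assumption: the enamide entering the key step is drawn as the E isomer expected from imine–enamide tautomerisation; the Z isomer would serve equally, since both alkene carbons become sp3 in the annulation.

**Route**

Step 1
Reactants: 1 3,4-dibromophenol
Product: 2 3,4-dibromophenyl isopropylcarbamate
Conditions: iPrNCO, Et3N (cat.), CH2Cl2, rt
Reagents that add atoms: isopropyl isocyanate, CC(C)N=C=O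
Why: Amine-catalysed addition of the phenol to the isocyanate (carbamoylation) gives an N–H carbamate that directs metalation and can later be cleaved by mild base.

Step 2
Reactants: 2 3,4-dibromophenyl isopropylcarbamate
Product: 6 3,4-dibromo-2-(trimethylsilyl)phenyl isopropylcarbamate, via N-silyl carbamate 3 (not isolated), via aryllithium 4 (not isolated), via N-silyl C-silyl carbamate 5 (not isolated)
Conditions: tBuMe2SiOTf, TMEDA, Et2O, 0 °C to rt; then Me3SiCl, LiN(iPr)2, THF, −78 °C (in situ trapping); aq. NaHSO4
Reagents that add atoms: chlorotrimethylsilane, C[Si](C)(C)Cl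
Why: In situ N-silylation masks the N–H, and directed ortho-metalation by the lithium amide then occurs at C2, the most acidic site because it is flanked by the carbamate oxygen and bromine. The amide base cannot undergo bromine–lithium exchange, Me3SiCl already present traps the aryllithium before LiBr is lost, and the N–Si bond is hydrolysed on work-up.

Step 3
Reactants: 6 3,4-dibromo-2-(trimethylsilyl)phenyl isopropylcarbamate
Product: 8 3,4-dibromo-2-(trimethylsilyl)phenyl trifluoromethanesulfonate, via silylphenol 7 (not isolated)
Conditions: 1,8-diazabicyclo[5.4.0]undec-7-ene (DBU), Et2NH, MeCN, 40 °C; then PhNTf2, rt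
Reagents that add atoms: N-phenylbis(trifluoromethanesulfonimide), O=S(=O)(N(c1ccccc1)S(=O)(=O)C(F)(F)F)C(F)(F)F
Why: The amidine base triggers E1cB fragmentation of the N–H carbamate to the phenoxide and isopropyl isocyanate, which diethylamine scavenges as a urea. The phenoxide is O-triflated in the same pot, so the silylphenol never meets acid.

Step 4
Reactants: 9 L-serine methyl ester hydrochloride
Product: 10 methyl N-tosyl-L-serinate
Conditions: TsCl, Et3N, CH2Cl2, 0 °C to rt
Reagents that add atoms: p-toluenesulfonyl chloride, Cc1ccc(S(=O)(=O)Cl)cc1
Why: The amine is far more nucleophilic than the primary alcohol, so N-sulfonylation is chemoselective. The chiral-pool stereocentre is kept here but destroyed in the next step.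

Step 5
Reactants: 10 methyl N-tosyl-L-serinate
Product: 12 methyl 2-[N-(tert-butoxycarbonyl)-N-tosylamino]acrylate, via bis-Boc serinate 11 (not isolated)
Conditions: Boc2O (2.5 equiv), 4-(dimethylamino)pyridine (cat.), MeCN, rt
Reagents that add atoms: di-tert-butyl dicarbonate, CC(C)(C)OC(=O)OC(=O)OC(C)(C)C
Why: Acyl-transfer catalysis puts Boc on the acidic sulfonamide nitrogen and on the hydroxyl. The tert-butyl carbonate is then lost by E1cB β-elimination from the acidified α-position, giving the N,N-diprotected dehydroalanine.

Step 6
Reactants: 12 methyl 2-[N-(tert-butoxycarbonyl)-N-tosylamino]acrylate; 13 5-bromoindole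
Product: 15 methyl (E)-3-(5-bromoindol-1-yl)-2-[(tert-butoxycarbonyl)amino]acrylate, via N-Boc imine 14 (not isolated)
Conditions: Cs2CO3, MeCN, rt
Reagents that add atoms: none
Why: Aza-Michael addition of the indolide through N1 to the acrylate is made possible by the two acceptor groups on nitrogen. The α-carbanion then expels p-toluenesulfinate from nitrogen (addition–elimination), and the N-acylimine tautomerises to the conjugated enamide, which restores the N–H needed in step 7. The E geometry is expected by analogy with azole adducts of this acceptor.

Step 7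
Reactants: 8 3,4-dibromo-2-(trimethylsilyl)phenyl trifluoromethanesulfonate; 15 methyl (E)-3-(5-bromoindol-1-yl)-2-[(tert-butoxycarbonyl)amino]acrylate
Product: 17 1-tert-butyl 2-methyl trans-4,5-dibromo-3-(5-bromoindol-1-yl)indoline-1,2-dicarboxylate (racemic 2S*,3S*; one enantiomer drawn), via 3,4-dibromobenzyne 16 (not isolated)
Conditions: Bu4N[Ph3SiF2] (TBAT, 2 equiv), 8 (1.5 equiv), THF, 23 °C
Reagents that add atoms: none
Why: Fluoride attacks silicon of 8 and triflate leaves, giving aryne 16; the carbamate nitrogen of 15 adds to the aryne carbon remote from bromine (N1'–C7a'), the aryl anion formed next to C4'–Br adds to the acrylate β-carbon that carries N1 (C3a'–C3'), and the ester enolate is protonated by a further N–H or on work-up. The closest known reaction is the fluoride-triggered formal [3+2] annulation of arynes with N-Boc dehydroalanine esters to N-Boc indoline-2-carboxylates, applied here to a β-heteroaryl congener and a dihalogenated aryne. The one ring formed, the primed five-membered ring, closes by 5-endo-trig conjugate addition of the aryl anion, the mode that operates in the parent reaction. C3' arises in the C–C bond formation without bias (racemate) and C2' is set by protonation of the enolate, for which the thermodynamically preferred trans arrangement of ester and indolyl is expected under the basic conditions; the cis epimer would serve as well because both centres are erased in step 8. The step needs regioselective N-attack, secured by the inductive pull of the bromine flanking the aryne, which distorts the triple bond so that the remote carbon is the electrophilic one and the charge develops beside bromine; it also needs ring closure to outrun proton capture or bromide loss by the aryl anion, secured by the intramolecular acceptor and aprotic THF. The lone pair of N1 belongs to the aromatic sextet, so it hardly deactivates the β-carbon and indolide is a poor leaving group from the enolate at room temperature.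

Step 8
Reactants: 17 1-tert-butyl 2-methyl trans-4,5-dibromo-3-(5-bromoindol-1-yl)indoline-1,2-dicarboxylate
Product: 18 1-tert-butyl 2-methyl 4,5-dibromo-3-(5-bromoindol-1-yl)indole-1,2-dicarboxylate
Conditions: DDQ (2 equiv), 1,4-dioxane, 100 °C
Reagents that add atoms: none
Why: Quinone dehydrogenation, by hydride abstraction from the doubly activated benzylic C3'–H and loss of the C2' proton, aromatises the primed ring and removes both stereocentres. The oxidation is done before any basic step so that indolide cannot be lost from C3' by β-elimination.

Step 9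
Reactants: 18 1-tert-butyl 2-methyl 4,5-dibromo-3-(5-bromoindol-1-yl)indole-1,2-dicarboxylate
Product: 20 4,5-dibromo-3-(5-bromoindol-1-yl)-1H-indole-2-carboxylic acid, via N-H indole ester 19 (not isolated)
Conditions: LiOH (6 equiv), THF/MeOH/H2O, 50 °C; then aq. HCl
Reagents that add atoms: lithium hydroxide, [Li+].[OH-]
Why: The Boc group on an electron-poor indole nitrogen is an activated carbamate that hydroxide or methoxide cleaves readily, and the methyl ester is saponified in the same operation. The aryl bromides are inert.

Step 10
Reactants: 20 4,5-dibromo-3-(5-bromoindol-1-yl)-1H-indole-2-carboxylic acid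
Product: 23 rivularin A (2,4,5-tribromo-3-(2,3,5-tribromoindol-1-yl)-1H-indole), via 3-bromo acid 21 (not isolated), via pentabromide 22 (not isolated)
Conditions: NBS (3.2 equiv), DMF, 0 °C to rt, dark
Reagents that add atoms: N-bromosuccinimide, O=C1CCC(=O)N1Br
Why: Electrophilic bromination should occur first at C3 of the unprimed indole, then ipso at C2' with loss of CO2 (Hunsdiecker-type bromodecarboxylation of an indole-2-carboxylic acid), and last at C2 of the 3-bromoindole. The remaining C–H positions sit on bromine-deactivated benzo rings, and the order of the three events does not change the product.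

**Compound list**

1 | 3,4-dibromophenol | Oc1ccc(Br)c(Br)c1 | starting material
2 | 3,4-dibromophenyl isopropylcarbamate | CC(C)NC(=O)Oc1ccc(Br)c(Br)c1 | intermediate
3 | 3,4-dibromophenyl N-(tert-butyldimethylsilyl)-N-isopropylcarbamate | CC(C)N(C(=O)Oc1ccc(Br)c(Br)c1)[Si](C)(C)C(C)(C)C | intermediate (not isolated)
4 | [2,3-dibromo-6-({N-(tert-butyldimethylsilyl)-N-isopropylcarbamoyl}oxy)phenyl]lithium | [Li]c1c(OC(=O)N(C(C)C)[Si](C)(C)C(C)(C)C)ccc(Br)c1Br | intermediate (not isolated)
5 | 3,4-dibromo-2-(trimethylsilyl)phenyl N-(tert-butyldimethylsilyl)-N-isopropylcarbamate | CC(C)N(C(=O)Oc1ccc(Br)c(Br)c1[Si](C)(C)C)[Si](C)(C)C(C)(C)C | intermediate (not isolated)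
6 | 3,4-dibromo-2-(trimethylsilyl)phenyl isopropylcarbamate | CC(C)NC(=O)Oc1ccc(Br)c(Br)c1[Si](C)(C)C | intermediate
7 | 3,4-dibromo-2-(trimethylsilyl)phenol (present as its amidinium phenoxide) | C[Si](C)(C)c1c(O)ccc(Br)c1Br | intermediate (not isolated)
8 | 3,4-dibromo-2-(trimethylsilyl)phenyl trifluoromethanesulfonate | C[Si](C)(C)c1c(OS(=O)(=O)C(F)(F)F)ccc(Br)c1Br | intermediate
9 | L-serine methyl ester hydrochloride | COC(=O)[C@@H](N)CO.Cl | starting material
10 | methyl N-tosyl-L-serinate | COC(=O)[C@@H](NS(=O)(=O)c1ccc(C)cc1)CO | intermediate
11 | methyl (S)-N-(tert-butoxycarbonyl)-O-(tert-butoxycarbonyl)-N-tosylserinate | COC(=O)[C@H](COC(=O)OC(C)(C)C)N(C(=O)OC(C)(C)C)S(=O)(=O)c1ccc(C)cc1 | intermediate (not isolated)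
12 | methyl 2-[N-(tert-butoxycarbonyl)-N-tosylamino]acrylate | C=C(N(C(=O)OC(C)(C)C)S(=O)(=O)c1ccc(C)cc1)C(=O)OC | intermediate
13 | 5-bromoindole | Brc1ccc2[nH]ccc2c1 | starting material
14 | methyl 3-(5-bromoindol-1-yl)-2-[(tert-butoxycarbonyl)imino]propanoate | COC(=O)C(Cn1ccc2cc(Br)ccc21)=NC(=O)OC(C)(C)C | intermediate (not isolated)
15 | methyl (E)-3-(5-bromoindol-1-yl)-2-[(tert-butoxycarbonyl)amino]acrylate | COC(=O)/C(NC(=O)OC(C)(C)C)=C\n1ccc2cc(Br)ccc21 | intermediate
16 | 3,4-dibromobenzyne (3,4-dibromo-1,2-didehydrobenzene) | BrC1=C(Br)C=CC#C1 | intermediate (not isolated)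
17 | 1-tert-butyl 2-methyl trans-4,5-dibromo-3-(5-bromoindol-1-yl)indoline-1,2-dicarboxylate (racemic, 2S*,3S*; one enantiomer drawn) | COC(=O)[C@@H]1[C@@H](n2ccc3cc(Br)ccc32)c2c(Br)c(Br)ccc2N1C(=O)OC(C)(C)C | intermediate
18 | 1-tert-butyl 2-methyl 4,5-dibromo-3-(5-bromoindol-1-yl)indole-1,2-dicarboxylate | COC(=O)c1c(-n2ccc3cc(Br)ccc32)c2c(Br)c(Br)ccc2n1C(=O)OC(C)(C)C | intermediate
19 | methyl 4,5-dibromo-3-(5-bromoindol-1-yl)-1H-indole-2-carboxylate | COC(=O)c1[nH]c2ccc(Br)c(Br)c2c1-n1ccc2cc(Br)ccc21 | intermediate (not isolated)
20 | 4,5-dibromo-3-(5-bromoindol-1-yl)-1H-indole-2-carboxylic acid | OC(=O)c1[nH]c2ccc(Br)c(Br)c2c1-n1ccc2cc(Br)ccc21 | intermediate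
21 | 4,5-dibromo-3-(3,5-dibromoindol-1-yl)-1H-indole-2-carboxylic acid | OC(=O)c1[nH]c2ccc(Br)c(Br)c2c1-n1cc(Br)c2cc(Br)ccc21 | intermediate (not isolated)
22 | 2,4,5-tribromo-3-(3,5-dibromoindol-1-yl)-1H-indole | Brc1[nH]c2ccc(Br)c(Br)c2c1-n1cc(Br)c2cc(Br)ccc21 | intermediate (not isolated)
23 | rivularin A, 2,4,5-tribromo-3-(2,3,5-tribromoindol-1-yl)-1H-indole | Brc1ccc2c(c1)c(Br)c(Br)n2-c1c(Br)[nH]c2ccc(Br)c(Br)c12 | target

**Count and risks**

Total: 10 steps. Longest linear sequence: 7 steps (steps 1–3 or steps 4–6, followed by steps 7–10).

Steps most likely to fail: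

1. Step 7. The aryl anion may be protonated before it cyclises, leaving only N-arylation. Nitrogen attack may be shared between the two aryne carbons. The enolate may eject indolide by β-elimination, or the anion beside bromine may lose bromide. The fallback avoids the aryne and makes the N1–C3' bond by copper catalysis. It sets out from 13, together with purchased 2,3-dibromobenzaldehyde and methyl azidoacetate, and returns at 18. Knoevenagel condensation (NaOMe, MeOH, −10 °C) should give methyl (Z)-2-azido-3-(2,3-dibromophenyl)acrylate F1. Hemetsberger–Knittel thermolysis in xylene at 140 °C should insert the nitrene into the only free ortho C–H and give methyl 4,5-dibromo-1H-indole-2-carboxylate F2. NIS in DMF should iodinate C3 to methyl 4,5-dibromo-3-iodo-1H-indole-2-carboxylate F3. Boc2O with 4-(dimethylamino)pyridine should give 1-tert-butyl 2-methyl 4,5-dibromo-3-iodoindole-1,2-dicarboxylate F4. Ullmann-type N-arylation of 13 with F4 (CuI, trans-N,N'-dimethylcyclohexane-1,2-diamine, K3PO4, toluene, 110 °C), in which the iodide reacts in preference to the aryl bromides, should deliver 18.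

2. Step 8. Hydride abstraction from an N-acylated indoline may be sluggish, and at the temperature needed the electron-rich unprimed indole may be oxidised. The fallback sets out from 17 and returns at 19. TFA in CH2Cl2 at 0 °C should remove Boc to give methyl trans-4,5-dibromo-3-(5-bromoindol-1-yl)indoline-2-carboxylate F5. MnO2 in CH2Cl2 at rt should dehydrogenate the free N–H indoline to 19, which is then isolated and saponified to 20 under the conditions of step 9.

3. Step 10. Ipso-bromodecarboxylation at the hindered C2' may lag behind nuclear bromination, so that forcing it brings over-bromination of the benzo rings or leaves the acid unconverted. The fallback separates decarboxylation from bromination; it sets out from 20 and returns at 23. Protodecarboxylation (Ag2CO3 cat., AcOH, DMSO, 120 °C) should give 4,5-dibromo-3-(5-bromoindol-1-yl)-1H-indole F6. NBS (3 equiv) in DMF should then brominate the free C2' of the 3-substituted N–H indole together with C3 and C2.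

**Further compounds**

F1 | step 7 | methyl (Z)-2-azido-3-(2,3-dibromophenyl)acrylate | COC(=O)/C(N=[N+]=[N-])=C/c1cccc(Br)c1Br
F2 | step 7 | methyl 4,5-dibromo-1H-indole-2-carboxylate | COC(=O)c1cc2c(Br)c(Br)ccc2[nH]1
F3 | step 7 | methyl 4,5-dibromo-3-iodo-1H-indole-2-carboxylate | COC(=O)c1[nH]c2ccc(Br)c(Br)c2c1I
F4 | step 7 | 1-tert-butyl 2-methyl 4,5-dibromo-3-iodoindole-1,2-dicarboxylate | COC(=O)c1c(I)c2c(Br)c(Br)ccc2n1C(=O)OC(C)(C)C
F5 | step 8 | methyl trans-4,5-dibromo-3-(5-bromoindol-1-yl)indoline-2-carboxylate (racemic) | COC(=O)[C@@H]1[C@@H](n2ccc3cc(Br)ccc32)c2c(Br)c(Br)ccc2N1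
F6 | step 10 | 4,5-dibromo-3-(5-bromoindol-1-yl)-1H-indole | Brc1ccc2c(c1)ccn2-c1c[nH]c2ccc(Br)c(Br)c12
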